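**Plan**

Numbering: ring A is C1 (OMe), C2 (Br), C3 (H), C4 (Br), C5 (H), C6 (O to ring B). Ring B is C1' (ether O), C2' (Br), C3' (H), C4' (Br), C5' (Br), C6' (OH).
Enabling feature: the two ring A bromines (C2, C4) lie ortho and para to the C1 oxygen, and the other ortho carbon, C6, holds the ether oxygen. A 2-aryloxycyclohexanone must end in this pattern when bromine aromatises it, so O-C6 can first be made as an sp3 C-O bond.
Cuts, in order: the mask on C6'-OH (isopropyl); C1O-CH3; C2-Br and C4-Br together with de-aromatisation of ring A to a cyclohexanone; O-C6 (SN2 on 2-chlorocyclohexanone); C2'-Br, C4'-Br and C1'-O, back to 2,6-dibromophenol.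
Forward: ring B is bought aromatic and dressed (steps 1-3). The saturated ring A carbocycle is hung on its oxygen (step 4), aromatised and brominated (step 5), then methylated and unmasked (steps 6-7). No ring is closed anywhere.
Stereochemistry: the target has no stereocentre. The one in ketone 9 is racemic and disappears in step 5.

Key step: step 5

**Step 1**
Reactants: 1 2,6-dibromophenol; 2 2-bromopropane
Product: 3 1,3-dibromo-2-isopropoxybenzene
Conditions: K2CO3, DMF, 60 °C
Reagents that add atoms: none
Why: Williamson ether synthesis, in which K2CO3 fully ionises the acidic flanked phenol in DMF and the phenoxide displaces bromide from the secondary halide, an excess of 2 covering what is lost to elimination.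

**Step 2**
Reactants: 3 1,3-dibromo-2-isopropoxybenzene
Product: 6 3-bromo-2-isopropoxyphenol, via aryllithium 4 (not isolated), via dimethyl arylboronate 5 (not isolated)
Conditions: n-BuLi (1.0 equiv), THF, −78 °C; B(OMe)3, −78 °C to rt; AcOH, 30% H2O2, 0 °C to rt
Reagents that add atoms: n-butyllithium, [Li]CCCC (lithium of 4 only); trimethyl borate, COB(OC)OC (boron and two methoxy groups of 5 only); hydrogen peroxide, OO (phenol oxygen of 6)
Why: Bromine-lithium exchange, borylation and peroxide ipso-hydroxylation, in which the two bromines of 3 are equivalent so no site choice arises, one equivalent of n-BuLi stops at the monolithio species, that species has no halogen beside the carbanion and so no aryne exit, and boron is exchanged for oxygen at the same carbon.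

**Step 3**
Reactants: 6 3-bromo-2-isopropoxyphenol
Product: 7 3,4,6-tribromo-2-isopropoxyphenol
Conditions: Br2 (2.05 equiv), AcOH, rt
Reagents that add atoms: bromine, BrBr
Why: Electrophilic aromatic bromination, in which the free hydroxyl directs to its open para and ortho carbons (C4' and C2'), the resident C5' bromine favours the same two sites, and C3'-H is activated only by the twisted isopropoxy group, so two equivalents should stop at 7.

**Step 4**
Reactants: 7 3,4,6-tribromo-2-isopropoxyphenol; 8 2-chlorocyclohexanone
Product: 9 2-(3,4,6-tribromo-2-isopropoxyphenoxy)cyclohexan-1-one (racemic)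
Conditions: K2CO3, DMF, 50 °C
Reagents that add atoms: none
Why: Williamson-type SN2 displacement at an alpha-halo ketone, the usual entry to 2-aryloxycyclohexanones, in which carbonyl activation lets this hindered phenoxide substitute the secondary chloride, its low basicity disfavours Favorskii rearrangement and elimination, and the new stereocentre is formed racemic without control because step 5 erases it.

**Step 5**
Reactants: 9 2-(3,4,6-tribromo-2-isopropoxyphenoxy)cyclohexan-1-one
Product: 12 2,4-dibromo-6-(3,4,6-tribromo-2-isopropoxyphenoxy)phenol, via dibromoenone 10 (not isolated), via monobromophenol 11 (not isolated)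
Conditions: Br2 (3.05 equiv), cat. HBr, dry AcOH, rt; 60 °C, N2 sweep; then Br2 (1.05 equiv), rt
Reagents that add atoms: bromine, BrBr
Why: Proposed new method: acid-catalysed enolisation delivers bromine to both carbons flanking the carbonyl (C2 twice, C6 once), the bromide on the aryloxy-bearing C6 is lost at once as HBr, and dibromoenone 10 is the expected resting point at room temperature. At 60 °C vinylogous enolisation and loss of a further HBr give a cyclohexadienone that tautomerises to bromophenol 11, which keeps one C2-Br bond of the gem-dibromide, and the last equivalent of Br2 then forms C4-Br by ordinary electrophilic substitution para to the new hydroxyl. The closest known reaction type is the bromination-dehydrobromination of cyclohexanones and cyclohexenones to ortho- and para-brominated phenols, which has not been shown for a ketone that carries an aryloxy group on its alpha carbon. No ring closes and no stereocentre is created: the existing six-membered carbocycle aromatises and the single stereocentre of 9 is erased. The site selectivity needed on ring A is secured by the C1 oxygen, whose only open ortho and para carbons are C2 and C4 because C6 holds the ether, so a different order of brominations and eliminations converges on the same product, and holding back the fourth equivalent until the ring is aromatic keeps free bromine away from the C5=C6 double bond of 10. The chemoselectivity needed towards ring B is secured by its three bromines, by the twisted isopropoxy group and by the position of its only C-H between two bromines; its two occupied ortho carbons shut off acid-induced cyclodehydration to a benzofuran, the dry medium prevents hydrolytic release of phenol 7 from brominated C6, and the nitrogen sweep with a 60 °C ceiling spares the isopropyl ether from HBr.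

**Step 6**
Reactants: 12 2,4-dibromo-6-(3,4,6-tribromo-2-isopropoxyphenoxy)phenol
Product: 13 1,2,5-tribromo-4-(3,5-dibromo-2-methoxyphenoxy)-3-isopropoxybenzene
Conditions: MeI, K2CO3, DMF, rt
Reagents that add atoms: iodomethane, CI
Why: Williamson O-methylation of the only free hydroxyl, an acidic dibromophenol that K2CO3 ionises completely and that attacks the unhindered methyl iodide without touching either ether.

**Step 7**
Reactants: 13 1,2,5-tribromo-4-(3,5-dibromo-2-methoxyphenoxy)-3-isopropoxybenzene
Product: 15 2,3,5-tribromo-6-(3,5-dibromo-2-methoxyphenoxy)phenol (CNP0282108.0), via aryloxydichloroborane 14 (not isolated)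
Conditions: BCl3 (1 M in CH2Cl2), CH2Cl2, −78 to 0 °C; then H2O
Reagents that add atoms: boron trichloride, ClB(Cl)Cl (boron and chlorine of 14 only)
Why: Lewis acid dealkylation of an aryl isopropyl ether, which ionises through an isopropyl-cation-like transition state at temperatures where the aryl methyl ether, needing SN2 attack of chloride on CH3, and the diaryl ether both persist.

**Compound list**

1 | 2,6-dibromophenol | Oc1c(Br)cccc1Br | starting material
2 | 2-bromopropane | CC(C)Br | starting material
3 | 1,3-dibromo-2-isopropoxybenzene | CC(C)Oc1c(Br)cccc1Br | intermediate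
4 | (3-bromo-2-isopropoxyphenyl)lithium (not isolated) | [Li]c1cccc(Br)c1OC(C)C | intermediate
5 | dimethyl (3-bromo-2-isopropoxyphenyl)boronate (not isolated) | COB(OC)c1cccc(Br)c1OC(C)C | intermediate
6 | 3-bromo-2-isopropoxyphenol | Oc1cccc(Br)c1OC(C)C | intermediate
7 | 3,4,6-tribromo-2-isopropoxyphenol | Oc1c(Br)cc(Br)c(Br)c1OC(C)C | intermediate
8 | 2-chlorocyclohexanone (racemic) | O=C1CCCCC1Cl | starting material
9 | 2-(3,4,6-tribromo-2-isopropoxyphenoxy)cyclohexan-1-one (racemic) | O=C1CCCCC1Oc1c(Br)cc(Br)c(Br)c1OC(C)C | intermediate
10 | 6,6-dibromo-2-(3,4,6-tribromo-2-isopropoxyphenoxy)cyclohex-2-en-1-one (not isolated) | O=C1C(Oc2c(Br)cc(Br)c(Br)c2OC(C)C)=CCCC1(Br)Br | intermediate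
11 | 2-bromo-6-(3,4,6-tribromo-2-isopropoxyphenoxy)phenol (not isolated) | Oc1c(Br)cccc1Oc1c(Br)cc(Br)c(Br)c1OC(C)C | intermediate
12 | 2,4-dibromo-6-(3,4,6-tribromo-2-isopropoxyphenoxy)phenol | Oc1c(Br)cc(Br)cc1Oc1c(Br)cc(Br)c(Br)c1OC(C)C | intermediate
13 | 1,2,5-tribromo-4-(3,5-dibromo-2-methoxyphenoxy)-3-isopropoxybenzene | COc1c(Br)cc(Br)cc1Oc1c(Br)cc(Br)c(Br)c1OC(C)C | intermediate
14 | dichloro[2,3,5-tribromo-6-(3,5-dibromo-2-methoxyphenoxy)phenoxy]borane (not isolated) | COc1c(Br)cc(Br)cc1Oc1c(Br)cc(Br)c(Br)c1OB(Cl)Cl | intermediate
15 | 2,3,5-tribromo-6-(3,5-dibromo-2-methoxyphenoxy)phenol | COc1c(Br)cc(Br)cc1Oc1c(Br)cc(Br)c(Br)c1O | target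

Total step count: 7. Longest linear sequence: 7.

**Steps most likely to fail**

Step 5.
- Bromine may add across the enol-ether double bond at the enone stage and end up on C5 or C3.
- Brominated C6 may solvolyse and expel the ring B phenol.
- The second dehydrobromination may stall.
- Hot HBr may strip the isopropyl group, after which C3' would be brominated.

The fallback buys ring A aromatic. It sets out from 7 and comes back at 12. Phenol 7 displaces fluoride from 2-fluorobenzaldehyde (K2CO3, DMAc, 140 °C, nucleophilic aromatic substitution) to give 2-(3,4,6-tribromo-2-isopropoxyphenoxy)benzaldehyde F1. Baeyer-Villiger oxidation with mCPBA in CH2Cl2 converts it to 2-(3,4,6-tribromo-2-isopropoxyphenoxy)phenyl formate F2. Methanolysis (cat. K2CO3, MeOH) frees 2-(3,4,6-tribromo-2-isopropoxyphenoxy)phenol F3. Two equivalents of Br2 in AcOH at rt then brominate ortho and para to the new hydroxyl to reach 12.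

Step 4. Substitution by the hindered, weakly nucleophilic phenoxide may be slower than base-induced Favorskii rearrangement, dehydrochlorination or self-condensation of the chloroketone. The fallback sets out from 7 and comes back at 9. The phenoxide opens cyclohexene oxide in the anti sense (Cs2CO3, 0.2 equiv, DMF, 100 °C) to give racemic trans-2-(3,4,6-tribromo-2-isopropoxyphenoxy)cyclohexan-1-ol F4. Dess-Martin periodinane in CH2Cl2 oxidises this alcohol to ketone 9.

Step 2. The exchange may be incomplete or run twice, or proton and bromine transfer between the aryllithium and unreacted 3 may scramble the substitution before boron arrives. The fallback replaces the organolithium by catalysis. It sets out from 3 and comes back at 6. Miyaura borylation of one of the two equivalent C-Br bonds (B2pin2 0.9 equiv, PdCl2(dppf), KOAc, dioxane, 80 °C) gives 2-(3-bromo-2-isopropoxyphenyl)-4,4,5,5-tetramethyl-1,3,2-dioxaborolane F5. After separation from unreacted 3, H2O2 in THF/water oxidises it to 6.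

**Further compounds**

F1 | step 5 | 2-(3,4,6-tribromo-2-isopropoxyphenoxy)benzaldehyde | O=Cc1ccccc1Oc1c(Br)cc(Br)c(Br)c1OC(C)C
F2 | step 5 | 2-(3,4,6-tribromo-2-isopropoxyphenoxy)phenyl formate | O=COc1ccccc1Oc1c(Br)cc(Br)c(Br)c1OC(C)C
F3 | step 5 | 2-(3,4,6-tribromo-2-isopropoxyphenoxy)phenol | Oc1ccccc1Oc1c(Br)cc(Br)c(Br)c1OC(C)C
F4 | step 4 | trans-2-(3,4,6-tribromo-2-isopropoxyphenoxy)cyclohexan-1-ol (racemic, 1R,2R drawn) | O[C@@H]1CCCC[C@H]1Oc1c(Br)cc(Br)c(Br)c1OC(C)C
F5 | step 2 | 2-(3-bromo-2-isopropoxyphenyl)-4,4,5,5-tetramethyl-1,3,2-dioxaborolane | CC(C)Oc1c(Br)cccc1B1OC(C)(C)C(C)(C)O1
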